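## Retrosynthetic overview

1. Target 35 ⇐ desilylation of 34 ⇐ C7 oxidation (enolate hydroxylation, then oxidation to the diosphenol) and C1=C2 dehydrogenation of enone ester 29 ⇐ ester union of bicyclic alcohol 14 with dienoic acid 27.
2. 14 ⇐ (S)-Wieland–Miescher ketone 5 by a methylative 1,2-carbonyl transposition in ring A (enol triflate → methyl coupling → hydroboration → oxidation → axial-selective reduction), with the ring B enone masked as a dithiolane.
3. 5 ⇐ triketone 3 ⇐ 2-methylcyclohexane-1,3-dione 1 + methyl vinyl ketone 2. The key C5–C6 bond is made by an intermolecular Michael addition; ring A comes preformed in 1, and ring B is closed second by a proline-catalysed aldol condensation that sets the quaternary stereocentre.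
4. 27 ⇐ aldehyde 23 + phosphonocrotonate 24 (vinylogous HWE); 23 ⇐ Evans titanium-enolate hydroxymethylation (aldol with formaldehyde) of butanoyl oxazolidinone 18.

Convention (one line): core locants follow eremophilane numbering (ring A = C1–C5 and C10, ring B = C5–C10; C5 = quaternary ring-fusion carbon, C4 and C3 its ring A neighbours in turn, C8 = ring B carbonyl carbon); α = the face carrying the C5 methyl, β = the opposite face.

## Route

Step 1
Reactants: 1 2-methylcyclohexane-1,3-dione; 2 methyl vinyl ketone (but-3-en-2-one)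
Product: 3 2-methyl-2-(3-oxobutyl)cyclohexane-1,3-dione
Conditions: H2O, AcOH (cat.), hydroquinone (trace), 75 °C
Reagents that add atoms: none
Why: Michael addition of the doubly stabilised C2 enol of the 1,3-dione to the unhindered enone forges the key C5–C6 bond and the quaternary carbon; no stereocentre arises because the two ring carbonyls are still enantiotopic.

Step 2
Reactants: 3 2-methyl-2-(3-oxobutyl)cyclohexane-1,3-dione
Product: 5 (S)-Wieland–Miescher ketone, via cis-fused ketol 4 (not isolated)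
Conditions: L-proline (5 mol %), DMSO, rt, 5 d; then recrystallisation (Et2O, −20 °C) to >99% ee
Reagents that add atoms: none
Why: In this Hajos–Parrish–Eder–Sauer–Wiechert aldol condensation the proline enamine of the side-chain ketone attacks one of the two enantiotopic ring carbonyls and the ketol dehydrates in situ, which sets C5 as (S) (about 70% ee crude, upgraded by crystallisation).

Step 3
Reactants: 5 (S)-Wieland–Miescher ketone
Product: 6 (5S)-C8 dithiolane of 5 (C4 ketone free; C9=C10 retained)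
Conditions: HSCH2CH2SH (1.05 equiv), p-toluenesulfonic acid monohydrate (cat.), AcOH, rt
Reagents that add atoms: ethane-1,2-dithiol, SCCS
Why: Acid-catalysed thioketalisation is selective for the unhindered conjugated carbonyl over the neopentylic C4 ketone and, unlike O-ketalisation, leaves the C9=C10 bond in place.

Step 4
Reactants: 6 (5S)-C8 dithiolane ketone
Product: 8 (5S)-C3=C4 enol triflate, via potassium enolate 7 (not isolated)
Conditions: KN(SiMe3)2, THF, −78 °C; then PhNTf2, −78 → 0 °C
Reagents that add atoms: N-phenylbis(trifluoromethanesulfonimide), O=S(=O)(N(c1ccccc1)S(=O)(=O)C(F)(F)F)C(F)(F)F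
Why: In this enolate O-triflation the C4 ketone can enolise only towards C3 because C5 is quaternary, so a single alkenyl triflate forms.

Step 5
Reactants: 8 (5S)-C3=C4 enol triflate
Product: 9 4,5-dimethyl-3,9(10)-diene C8 dithiolane
Conditions: MeMgBr (1.5 equiv), Fe(acac)3 [iron tris(acetylacetonate), 5 mol %], THF/NMP, −20 → 0 °C
Reagents that add atoms: methylmagnesium bromide, C[Mg]Br
Why: Iron-catalysed Kumada-type cross-coupling of the alkenyl triflate with the methyl Grignard reagent installs the C4 methyl carbon under conditions that tolerate the dithiolane.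

Step 6
Reactants: 9 4,5-dimethyl-3,9(10)-diene C8 dithiolane
Product: 11 (3R,4R,5R)-3β-hydroxy-4α,5α-dimethyl-9(10)-ene C8 dithiolane, via 3β-alkylborane 10 (not isolated)
Conditions: BH3·THF (1.1 equiv), THF, 0 °C → rt; then NaBO3·4H2O, H2O, rt
Reagents that add atoms: sodium perborate (NaBO3·4H2O, peroxoborate dimer), [Na+].[Na+].O[B-]1(O)OO[B-](O)(O)OO1
Why: In this Brown hydroboration–oxidation, borane adds syn to the C3=C4 alkene from the β face, opposite the axial C5 methyl, with boron at C3 (far less hindered than C9 beside the dithiolane); C4–H is therefore β (4-methyl cis to 5-methyl) and retentive perborate oxidation, which spares sulfur, gives the 3β-alcohol.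

Step 7
Reactants: 11 3β-hydroxy-4α,5α-dimethyl-9(10)-ene C8 dithiolane
Product: 12 (4R,5R)-4α,5α-dimethyl-9(10)-en-3-one C8 dithiolane
Conditions: (COCl)2, DMSO, CH2Cl2, −78 °C; Et3N, −78 → −20 °C
Reagents that add atoms: none
Why: Swern oxidation gives the C3 ketone without oxidising the thioketal and, being cold with brief base contact, without epimerising C4.

Step 8
Reactants: 12 4α,5α-dimethyl-9(10)-en-3-one C8 dithiolane
Product: 13 (3S,4R,5R)-3α-hydroxy-4α,5α-dimethyl-9(10)-ene C8 dithiolane
Conditions: Li[HB(s-Bu)3], THF, −78 °C; then H2O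
Reagents that add atoms: none
Why: In this bulky-hydride (L-Selectride-type) reduction the hydride attacks C3 equatorially from the β face, the axial α trajectory being blocked by the syn-axial C5 methyl, which gives the axial 3α-alcohol cis to both methyls.

Step 9
Reactants: 13 3α-hydroxy-4α,5α-dimethyl-9(10)-ene C8 dithiolane
Product: 14 (4aR,5R,6S)-6-hydroxy-4a,5-dimethyl-4,4a,5,6,7,8-hexahydronaphthalen-2(3H)-one
Conditions: MeI (excess), CaCO3, MeCN/H2O (4:1), 60 °C
Reagents that add atoms: water, O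
Why: Dethioketalisation by S-methylation and hydrolysis of the resulting sulfonium/thionium species unmasks the conjugated C8 ketone under buffered conditions that leave the alcohol and all stereocentres untouched.

Step 10
Reactants: 15 (R)-4-benzyloxazolidin-2-one; 16 butanoyl chloride
Product: 18 (R)-4-benzyl-3-butanoyloxazolidin-2-one, via lithium oxazolidinide 17 (not isolated)
Conditions: n-BuLi, THF, −78 °C; then 16, −78 → 0 °C
Reagents that add atoms: none
Why: N-Acylation of the lithiated Evans auxiliary by the acid chloride is clean and does not touch the auxiliary stereocentre.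

Step 11
Reactants: 18 (R)-4-benzyl-3-butanoyloxazolidin-2-one
Product: 20 (R)-4-benzyl-3-[(S)-2-(hydroxymethyl)butanoyl]oxazolidin-2-one, via chlorotitanium Z-enolate 19 (not isolated)
Conditions: TiCl4, i-Pr2NEt, CH2Cl2, 0 °C; then 1,3,5-trioxane, TiCl4, 0 °C
Reagents that add atoms: 1,3,5-trioxane, C1OCOCO1
Why: In this Evans titanium-enolate aldol reaction with formaldehyde (released from trioxane by TiCl4), the chelated Z-enolate is attacked on the face opposite the benzyl group, giving the (S) α-stereocentre with >95:5 dr.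

Step 12
Reactants: 20 (R)-4-benzyl-3-[(S)-2-(hydroxymethyl)butanoyl]oxazolidin-2-one
Product: 21 (R)-4-benzyl-3-[(S)-2-{[(tert-butyldimethylsilyl)oxy]methyl}butanoyl]oxazolidin-2-one
Conditions: TBSCl, imidazole, DMF, rt
Reagents that add atoms: tert-butyldimethylsilyl chloride, CC(C)(C)[Si](C)(C)Cl
Why: Silylation of the primary alcohol (Corey conditions) protects the future side-chain hydroxyl through the rest of the route.

Step 13
Reactants: 21 TBS-protected hydroxymethyl imide
Product: 22 (R)-2-{[(tert-butyldimethylsilyl)oxy]methyl}butan-1-ol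
Conditions: LiBH4, MeOH (1 equiv), THF, 0 °C
Reagents that add atoms: none
Why: Reductive cleavage of the imide by LiBH4 gives the primary alcohol and returns the auxiliary without enolising the stereocentre or inducing silyl migration at 0 °C.

Step 14
Reactants: 22 (R)-2-{[(tert-butyldimethylsilyl)oxy]methyl}butan-1-ol
Product: 23 (S)-2-{[(tert-butyldimethylsilyl)oxy]methyl}butanal
Conditions: Dess–Martin periodinane, CH2Cl2, 0 °C → rt (used at once)
Reagents that add atoms: none
Why: Dess–Martin oxidation gives the α-branched aldehyde under non-basic conditions, so the stereocentre does not epimerise.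

Step 15
Reactants: 23 (S)-2-{[(tert-butyldimethylsilyl)oxy]methyl}butanal; 24 triethyl (E)-4-phosphonobut-2-enoate
Product: 26 ethyl (2E,4E,6R)-6-{[(tert-butyldimethylsilyl)oxy]methyl}octa-2,4-dienoate, via lithiated phosphonate 25 (not isolated)
Conditions: 24, LiN(SiMe3)2, THF, −78 °C; then 23, −78 → 0 °C
Reagents that add atoms: none
Why: Vinylogous Horner–Wadsworth–Emmons olefination with the stabilised phosphonocrotonate anion gives the (2E,4E)-dienoate with high E selectivity at low temperature without epimerising the aldehyde.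

Step 16
Reactants: 26 ethyl (2E,4E,6R)-dienoate
Product: 27 (2E,4E,6R)-6-{[(tert-butyldimethylsilyl)oxy]methyl}octa-2,4-dienoic acid
Conditions: LiOH·H2O, THF/MeOH/H2O, rt; then 1 M HCl to pH 3–4, 0 °C
Reagents that add atoms: lithium hydroxide, [Li+].[OH-]
Why: Saponification cleaves the ethyl ester while the primary TBS ether and the diene geometry survive aqueous LiOH at room temperature.

Step 17
Reactants: 27 (2E,4E,6R)-dienoic acid; 14 (4aR,5R,6S)-hydroxy enone
Product: 29 (1R,2S,8aR)-1,8a-dimethyl-6-oxo-1,2,3,4,6,7,8,8a-octahydronaphthalen-2-yl (2E,4E,6R)-6-{[(tert-butyldimethylsilyl)oxy]methyl}octa-2,4-dienoate, via mixed anhydride 28 (not isolated)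
Conditions: 27 (1.3 equiv), 2,4,6-trichlorobenzoyl chloride, Et3N, THF, rt; then 14, 4-(dimethylamino)pyridine, toluene, rt → 40 °C
Reagents that add atoms: none
Why: In this Yamaguchi esterification the mixed 2,4,6-trichlorobenzoic anhydride, activated by 4-(dimethylamino)pyridine, acylates the hindered axial 3α-alcohol with retention at C3.

Step 18
Reactants: 29 enone ester
Product: 30 (1R,2S,8aR)-1,8a-dimethyl-6-oxo-1,2,6,7,8,8a-hexahydronaphthalen-2-yl (2E,4E,6R)-6-{[(tert-butyldimethylsilyl)oxy]methyl}octa-2,4-dienoate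
Conditions: chloranil (1.5 equiv), t-BuOH, reflux
Reagents that add atoms: none
Why: Chloranil dehydrogenation through the extended C8 dienol removes hydride from C2 and gives the linear 1,9(10)-dien-8-one selectively (the classical enone to linear dienone conversion), the acyl group preventing oxidation at C3.

Step 19
Reactants: 30 linear dienone ester
Product: 32 7-hydroxy derivative of 30 (C7 epimers), via potassium enolate 31 (not isolated)
Conditions: KN(SiMe3)2, THF, −78 °C; then 3-phenyl-2-(phenylsulfonyl)oxaziridine, −78 °C; AcOH quench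
Reagents that add atoms: 3-phenyl-2-(phenylsulfonyl)oxaziridine, O=S(=O)(N1OC1c1ccccc1)c1ccccc1
Why: In this Davis enolate oxidation, kinetic deprotonation at the α′ carbon C7 gives the cross-conjugated enolate, which the oxaziridine hydroxylates; the uncontrolled C7 centre is destroyed in the next step.

Step 20
Reactants: 32 7-hydroxy dienone ester
Product: 34 (1R,2S,8aS)-7-hydroxy-1,8a-dimethyl-6-oxo-1,2,6,8a-tetrahydronaphthalen-2-yl (2E,4E,6R)-6-{[(tert-butyldimethylsilyl)oxy]methyl}octa-2,4-dienoate, via 7,8-dione 33 (not isolated)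
Conditions: Dess–Martin periodinane, CH2Cl2, 0 °C → rt
Reagents that add atoms: none
Why: Dess–Martin oxidation of the acyloin gives the 7,8-dione, which enolises spontaneously towards C6 (the only enolisable side, C5 being quaternary) to the cross-conjugated diosphenol.

Step 21
Reactants: 34 TBS-protected diosphenol ester
Product: 35 septeremophilane E
Conditions: HF·pyridine, pyridine, THF, 0 °C → rt
Reagents that add atoms: none
Why: Fluoride-mediated desilylation under buffered conditions frees the primary alcohol without touching the dienoate ester, the diosphenol or any stereocentre.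

## Compound list

1 | 2-methylcyclohexane-1,3-dione | CC1C(=O)CCCC1=O | starting material
2 | methyl vinyl ketone (but-3-en-2-one) | CC(=O)C=C | starting material
3 | 2-methyl-2-(3-oxobutyl)cyclohexane-1,3-dione | CC(=O)CCC1(C)C(=O)CCCC1=O | intermediate
4 | (4aS,8aS)-4a-hydroxy-8a-methyloctahydronaphthalene-1,6-dione (cis-fused ketol, OH cis to CH3; not isolated) | C[C@]12CCC(=O)C[C@@]1(O)CCCC2=O | intermediate
5 | (S)-Wieland–Miescher ketone, (S)-8a-methyl-3,4,8,8a-tetrahydronaphthalene-1,6(2H,7H)-dione | C[C@]12CCC(=O)C=C1CCCC2=O | intermediate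
6 | (5S)-C8 1,3-dithiolane (ethylene dithioketal of the enone carbonyl) of 5; C4 ketone free, C9=C10 retained | C[C@]12CCC3(SCCS3)C=C1CCCC2=O | intermediate
7 | potassium C3=C4 enolate of 6 (not isolated) | C[C@]12CCC3(SCCS3)C=C1CCC=C2[O-].[K+] | intermediate
8 | (5S)-4-(trifluoromethylsulfonyloxy)-5-methyl-3,9(10)-diene C8 dithiolane (enol triflate) | C[C@]12CCC3(SCCS3)C=C1CCC=C2OS(=O)(=O)C(F)(F)F | intermediate
9 | 4,5-dimethyl-3,9(10)-diene C8 dithiolane (C5 spatially unchanged; CIP label becomes 5R) | C[C@]12CCC3(SCCS3)C=C1CCC=C2C | intermediate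
10 | 3β-boryl-4α,5α-dimethyl-9(10)-ene C8 dithiolane (monoalkylborane; not isolated) | B[C@@H]1CCC2=CC3(SCCS3)CC[C@]2(C)[C@H]1C | intermediate
11 | (3R,4R,5R)-3β-hydroxy-4α,5α-dimethyl-9(10)-ene C8 dithiolane (OH trans to both methyls, methyls cis) | O[C@@H]1CCC2=CC3(SCCS3)CC[C@]2(C)[C@H]1C | intermediate
12 | (4R,5R)-4α,5α-dimethyl-9(10)-en-3-one C8 dithiolane | O=C1CCC2=CC3(SCCS3)CC[C@]2(C)[C@H]1C | intermediate
13 | (3S,4R,5R)-3α-hydroxy-4α,5α-dimethyl-9(10)-ene C8 dithiolane (OH and both methyls all cis) | O[C@H]1CCC2=CC3(SCCS3)CC[C@]2(C)[C@H]1C | intermediate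
14 | (4aR,5R,6S)-6-hydroxy-4a,5-dimethyl-4,4a,5,6,7,8-hexahydronaphthalen-2(3H)-one (core: 3α-OH, 4α-Me, 5α-Me, 9(10)-en-8-one) | O[C@H]1CCC2=CC(=O)CC[C@]2(C)[C@H]1C | intermediate
15 | (R)-4-benzyloxazolidin-2-one | O=C1N[C@H](Cc2ccccc2)CO1 | starting material
16 | butanoyl chloride | CCCC(=O)Cl | starting material
17 | lithium (R)-4-benzyl-2-oxooxazolidin-3-ide (not isolated) | [Li+].O=C1[N-][C@H](Cc2ccccc2)CO1 | intermediate
18 | (R)-4-benzyl-3-butanoyloxazolidin-2-one | CCCC(=O)N1[C@H](Cc2ccccc2)COC1=O | intermediate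
19 | trichlorotitanium (Z)-enolate of 18 (not isolated) | CC/C=C(\O[Ti](Cl)(Cl)Cl)N1[C@H](Cc2ccccc2)COC1=O | intermediate
20 | (R)-4-benzyl-3-[(S)-2-(hydroxymethyl)butanoyl]oxazolidin-2-one | CC[C@@H](CO)C(=O)N1[C@H](Cc2ccccc2)COC1=O | intermediate
21 | (R)-4-benzyl-3-[(S)-2-{[(tert-butyldimethylsilyl)oxy]methyl}butanoyl]oxazolidin-2-one | CC[C@@H](CO[Si](C)(C)C(C)(C)C)C(=O)N1[C@H](Cc2ccccc2)COC1=O | intermediate
22 | (R)-2-{[(tert-butyldimethylsilyl)oxy]methyl}butan-1-ol | CC[C@@H](CO[Si](C)(C)C(C)(C)C)CO | intermediate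
23 | (S)-2-{[(tert-butyldimethylsilyl)oxy]methyl}butanal | CC[C@@H](CO[Si](C)(C)C(C)(C)C)C=O | intermediate
24 | triethyl (E)-4-phosphonobut-2-enoate (triethyl 4-phosphonocrotonate) | CCOC(=O)/C=C/CP(=O)(OCC)OCC | starting material
25 | lithiated 24 (phosphonate-stabilised allyl anion; not isolated) | [Li+].CCOC(=O)/C=C/[CH-]P(=O)(OCC)OCC | intermediate
26 | ethyl (2E,4E,6R)-6-{[(tert-butyldimethylsilyl)oxy]methyl}octa-2,4-dienoate | CC[C@@H](CO[Si](C)(C)C(C)(C)C)/C=C/C=C/C(=O)OCC | intermediate
27 | (2E,4E,6R)-6-{[(tert-butyldimethylsilyl)oxy]methyl}octa-2,4-dienoic acid | CC[C@@H](CO[Si](C)(C)C(C)(C)C)/C=C/C=C/C(=O)O | intermediate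
28 | mixed anhydride of 27 with 2,4,6-trichlorobenzoic acid (not isolated) | CC[C@@H](CO[Si](C)(C)C(C)(C)C)/C=C/C=C/C(=O)OC(=O)c1c(Cl)cc(Cl)cc1Cl | intermediate
29 | (1R,2S,8aR)-1,8a-dimethyl-6-oxo-1,2,3,4,6,7,8,8a-octahydronaphthalen-2-yl (2E,4E,6R)-6-{[(tert-butyldimethylsilyl)oxy]methyl}octa-2,4-dienoate (3α-ester of 14) | CC[C@@H](CO[Si](C)(C)C(C)(C)C)/C=C/C=C/C(=O)O[C@H]1CCC2=CC(=O)CC[C@]2(C)[C@H]1C | intermediate
30 | (1R,2S,8aR)-1,8a-dimethyl-6-oxo-1,2,6,7,8,8a-hexahydronaphthalen-2-yl (2E,4E,6R)-6-{[(tert-butyldimethylsilyl)oxy]methyl}octa-2,4-dienoate (linear 1,9(10)-dien-8-one) | CC[C@@H](CO[Si](C)(C)C(C)(C)C)/C=C/C=C/C(=O)O[C@H]1C=CC2=CC(=O)CC[C@]2(C)[C@H]1C | intermediate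
31 | potassium C7=C8 enolate of 30 (not isolated) | CC[C@@H](CO[Si](C)(C)C(C)(C)C)/C=C/C=C/C(=O)O[C@H]1C=CC2=CC([O-])=CC[C@]2(C)[C@H]1C.[K+] | intermediate
32 | 7-hydroxy derivative of 30 (α′-hydroxy dienone, C7 epimers) | CC[C@@H](CO[Si](C)(C)C(C)(C)C)/C=C/C=C/C(=O)O[C@H]1C=CC2=CC(=O)C(O)C[C@]2(C)[C@H]1C | intermediate
33 | 7,8-dione from 32 (not isolated) | CC[C@@H](CO[Si](C)(C)C(C)(C)C)/C=C/C=C/C(=O)O[C@H]1C=CC2=CC(=O)C(=O)C[C@]2(C)[C@H]1C | intermediate
34 | (1R,2S,8aS)-7-hydroxy-1,8a-dimethyl-6-oxo-1,2,6,8a-tetrahydronaphthalen-2-yl (2E,4E,6R)-6-{[(tert-butyldimethylsilyl)oxy]methyl}octa-2,4-dienoate | CC[C@@H](CO[Si](C)(C)C(C)(C)C)/C=C/C=C/C(=O)O[C@H]1C=CC2=CC(=O)C(O)=C[C@]2(C)[C@H]1C | intermediate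
35 | septeremophilane E, (1R,2S,8aS)-7-hydroxy-1,8a-dimethyl-6-oxo-1,2,6,8a-tetrahydronaphthalen-2-yl (2E,4E,6R)-6-(hydroxymethyl)octa-2,4-dienoate | CC[C@H](/C=C/C=C/C(=O)O[C@H]1C=CC2=CC(=O)C(O)=C[C@]2(C)[C@H]1C)CO | target

## Step count and risks

Total steps: 21. Longest linear sequence: 14 steps (steps 1–9, then 17–21); the side-chain branch (steps 10–16) is 7 steps before the union.

Three steps most likely to fail:

Step 6 (hydroboration of 9). The risk is competing attack of borane on the C9=C10 alkene beside the dithiolane, or sulfur oxidation during work-up. Fallback: set out from 9 and remove the dithioketal first (MeI, CaCO3, aqueous MeCN) to give the 4,5-dimethyl-3,9(10)-dien-8-one F1. Reduce its carbonyl under Luche conditions (NaBH4, CeCl3·7H2O, MeOH) to the C8 allylic alcohol F2, and silylate (TBDPSCl, imidazole) to the C8 TBDPS ether F3. In F3 the C9=C10 alkene is an electron-poor, sterically screened allylic silyl ether and no sulfur is present. Hydroboration–oxidation (BH3·THF; NaOH, H2O2) then gives the 3β-alcohol F4, Dess–Martin periodinane the 3-ketone F5, Li[HB(s-Bu)3] the 3α-alcohol F6, and n-Bu4NF the 3α,8-diol F7. MnO2 in CH2Cl2 oxidises only the allylic C8 alcohol, which comes back to the route at 14.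

Step 18 (chloranil dehydrogenation of 29). The risk is sluggish or unselective hydride abstraction next to the C3 ester, or over-oxidation in ring B. Fallback: set out from 29 and form the thermodynamic extended silyl dienol ether F8 (TBSOTf, Et3N, CH2Cl2, 0 °C → rt; C8–OTBS, C8=C9 and C10=C1). Subject it to Saegusa–Ito oxidation with Pd(OAc)2 in MeCN at rt, which gives the linear dienone and comes back to the route at 30.

Step 19 (Davis α′-hydroxylation of 30). The risk is competing deprotonation at C3 or in the dienoate chain, or imino-aldol capture of the enolate. Fallback: set out from 30 and condense the C7 methylene with t-BuOCH(NMe2)2 (toluene, 80 °C, no strong base) to give the C7 dimethylaminomethylene ketone F9. Cleave its enamine C=C with singlet oxygen (O2, tetraphenylporphyrin, hν, CH2Cl2, −78 °C), which gives the 7,8-dione 33 directly; this tautomerises and comes back to the route at 34, so step 20 is not needed.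

## Further compounds

F1 | step 6 | 4,5-dimethyl-3,9(10)-dien-8-one, (4aR)-4a,5-dimethyl-4,4a,7,8-tetrahydronaphthalen-2(3H)-one | C[C@]12CCC(=O)C=C1CCC=C2C
F2 | step 6 | 4,5-dimethyl-3,9(10)-dien-8-ol (C8 epimers, mainly pseudo-equatorial OH) | C[C@]12CCC(O)C=C1CCC=C2C
F3 | step 6 | 8-(tert-butyldiphenylsilyloxy)-4,5-dimethyl-3,9(10)-diene | C[C@]12CCC(O[Si](c3ccccc3)(c3ccccc3)C(C)(C)C)C=C1CCC=C2C
F4 | step 6 | 3β-hydroxy-4α,5α-dimethyl-8-(tert-butyldiphenylsilyloxy)-9(10)-ene | O[C@@H]1CCC2=CC(O[Si](c3ccccc3)(c3ccccc3)C(C)(C)C)CC[C@]2(C)[C@H]1C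
F5 | step 6 | 4α,5α-dimethyl-8-(tert-butyldiphenylsilyloxy)-9(10)-en-3-one | O=C1CCC2=CC(O[Si](c3ccccc3)(c3ccccc3)C(C)(C)C)CC[C@]2(C)[C@H]1C
F6 | step 6 | 3α-hydroxy-4α,5α-dimethyl-8-(tert-butyldiphenylsilyloxy)-9(10)-ene | O[C@H]1CCC2=CC(O[Si](c3ccccc3)(c3ccccc3)C(C)(C)C)CC[C@]2(C)[C@H]1C
F7 | step 6 | 4α,5α-dimethyl-9(10)-ene-3α,8-diol | O[C@H]1CCC2=CC(O)CC[C@]2(C)[C@H]1C
F8 | step 18 | extended C8 tert-butyldimethylsilyl dienol ether of 29 (8-silyloxy-1(10),8-diene) | CC[C@@H](CO[Si](C)(C)C(C)(C)C)/C=C/C=C/C(=O)O[C@H]1CC=C2C=C(O[Si](C)(C)C(C)(C)C)CC[C@]2(C)[C@H]1C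
F9 | step 19 | 7-(dimethylaminomethylene) derivative of 30 (enaminone) | CC[C@@H](CO[Si](C)(C)C(C)(C)C)/C=C/C=C/C(=O)O[C@H]1C=CC2=CC(=O)C(=CN(C)C)C[C@]2(C)[C@H]1C
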